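Remark (assumption on the chemistry): the target is taken exactly as drawn, i.e. (2Z,6S,7S,10E,12R) in geranylgeraniol numbering (C1 = CH2OH on C2, C20 = CH2OH on C3, C19 = CH3 on C7, C18 = CH3 on C11, C16/C17 = CH3 on C15). This numbering is used for target atoms throughout.

## Analysis of the target

The target is an acyclic C20 diterpenoid monoacetate whose only ring is the C6–C7 oxirane. It has three stereocentres: C6 (S) and C7 (S) in the trans-configured 2,2,3-trisubstituted epoxide, and C12 (R) in the allylic acetate. C7 and C12 are four carbons apart, so neither can control the other and each must be set by a reagent. Two olefin geometries must also be fixed: 10E, and 2Z, which holds C1 and C20 cis as a (Z)-2-substituted but-2-ene-1,4-diol. The sensitive groups are the epoxide (acid; the C20 hydroxyl lies five atoms from C6 and would open it intramolecularly), the allylic C12 acetate (ionisation, SN2′, base) and the cis-enediol (cyclodehydration to a 2,5-dihydrofuran). The real difficulty is selectivity among like groups: four trisubstituted π-sites of which only C6=C7 is epoxidised, and three hydroxyls of which only the secondary one is acetylated. Two features of this structure are used here. Atoms C20, C3, C2 and C1 with their two oxygens are a 3-substituted furan ring in latent form (furan C2, C3, C4, C5 = target C20, C3, C2, C1). Atoms C5–C12 with C19 and C18 are the intact carbon chain of geraniol (C5 = its carbinol carbon, C12 = its (E)-terminal methyl).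

## Retrosynthetic reasoning

**15 to 12.** The first cut is made in the oxidation pattern, not in a C–C bond. The two primary C–OH groups and the Z-configured C2=C3 bond of 15 are traced back to the furan ring of 12, whose ring oxygen bridges C20 and C1. The forward reaction is a [4+2] photooxygenation across C20/C1 followed by reductive opening. This cut means the two primary hydroxyls do not exist while C12 is acetylated, the Z geometry is inherited from the ring, and the diol is freed only at the end without acid.

**12 to 11 to 10.** The C14=C15 bond is cut by cross-metathesis, and the ester C–O bond by acylation. A prenyl group cannot be delivered to a carbonyl with linear regiochemistry, because allylic transposition gives the branched isomer. An allyl group followed by exchange of its methylene for an isopropylidene is reliable.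

**10 to 9.** The C12–C13 bond is cut, leading back to enal 9. The forward reaction is a reagent-controlled allyl addition that sets C12 (R). The cut is placed here because C12 becomes a carbonyl carbon directly when the terminal methyl of the geraniol chain is oxidised.

**9 to 7.** The C12–O bond is cut: allylic oxidation of the (E)-methyl of the isopropylidene in 7. Because 7 has a single olefin there is no regiochemical question. The forward reaction has to give the E geometry and spare furan and epoxide.

**7 to 3 and 6.** The C4–C5 bond is cut. This is the seam between the five-carbon furan unit (C1–C4, C20) and the ten-carbon geraniol unit. C5 is the carbinol carbon of geraniol, so the hydroxyl that first directs the epoxidation then becomes the leaving group in 3. The forward reaction must achieve SN2 displacement at C5 without opening the adjacent epoxide.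

**3 to 2 to 1, and 6 to 5 to 4.** The epoxide C–O bonds come from hydroxyl-directed asymmetric epoxidation of 1, which sets C6 and C7 together. The organomagnesium 6 comes from alcohol 4 through chloride 5.

## Alternatives that were turned down

Alternative 1: (textbook) Disconnection at C3–C4 with a preformed maleate. The forward key step is syn-carbocupration of an acetylenedicarboxylate ester by the organocopper reagent from homoallylic iodide A1, giving maleate A2. This is followed by hydride reduction, bis-silylation, late epoxidation of C6=C7 and reduction of a C12 ketone. It was turned down for three reasons: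
- An organometallic at C4 cannot carry the C6–C7 epoxide, because 3-exo-tet closure gives a cyclopropylcarbinol. The epoxide must therefore be introduced into a polyene without a directing hydroxyl, where C6=C7, C10=C11 and C14=C15 are electronically alike. A Shi epoxidation would additionally need the enantiomeric series of the fructose-derived ketone.
- The ester reduction cannot coexist with the C12 acetate. Two silyl ethers must go on and come off, the removal taking place beside the epoxide and the free C20 hydroxyl.
- The route is estimated at fourteen or more steps.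

Alternative 2: Disconnection at C11–C12 by lithiation–borylation. The forward key step is sparteine-mediated lithiation of carbamate A3, capture by alkenylboronate A4, 1,2-metallate rearrangement and oxidation to alcohol A5. It was turned down because A4 is not simpler than its product. Boron must sit on C11, which in geraniol is the isopropylidene carbon, so the terminal three carbons of geraniol would have to be cut off and a trisubstituted alkenylboronate rebuilt with geometric control. This costs three to four extra steps and adds an E/Z risk. The alkyllithium base also threatens the furan α-positions, and the magnesium halide used to drive the rearrangement threatens the epoxide. The gain is C12 alone, which allylation sets equally well.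

Alternative 3: Disconnection at C12–C13 by [2,3]-Wittig rearrangement. The forward key step is deprotonation of the bis-allylic ether A6 at C12 and sigmatropic shift onto the vinyl terminus. It would form C12–C13 and the C14=C15 isopropylidene in one operation and give the skeleton of A5. It was turned down on stereocontrol. The migrating terminus (CMe2) is achiral, the nearest stereocentre (C7) is five bonds away, and chiral-base versions on non-stabilised bis-allyl ethers are only moderately selective. A5 would arise as a C12 epimer mixture needing an oxidation/reduction correction, which erases the saving. The strong base would also lithiate the furan and open the way to a competing [1,2]-shift.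

Key step: step 9

## Route

Step 1
Reactants: 1 geraniol [(2E)-3,7-dimethylocta-2,6-dien-1-ol]
Product: 2 [(2S,3S)-3-methyl-3-(4-methylpent-3-en-1-yl)oxiran-2-yl]methanol
Conditions: Ti(OiPr)4 (cat.), L-(+)-diisopropyl tartrate (cat.), t-BuOOH, 4 Å MS, CH2Cl2, –20 °C
Reagents that add atoms: tert-butyl hydroperoxide, CC(C)(C)OO
Why: Sharpless asymmetric epoxidation: the allylic hydroxyl directs the titanium-bound peroxide to the allylic double bond only (target C6=C7; the distal isopropylidene is left), and the natural L-(+)-tartrate ester should deliver oxygen to the face that gives the (2S,3S)-epoxy alcohol, i.e. target C6 (S) and C7 (S) together.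

Step 2
Reactants: 2 [(2S,3S)-3-methyl-3-(4-methylpent-3-en-1-yl)oxiran-2-yl]methanol
Product: 3 [(2S,3S)-3-methyl-3-(4-methylpent-3-en-1-yl)oxiran-2-yl]methyl 4-methylbenzenesulfonate
Conditions: TsCl, Et3N, DMAP (cat.), CH2Cl2, 0 °C
Reagents that add atoms: 4-methylbenzenesulfonyl chloride, Cc1ccc(cc1)S(=O)(=O)Cl
Why: Sulfonylation of the primary alcohol; the epoxide stereocentres are not involved, and the directing hydroxyl is turned into the leaving group for the C4–C5 coupling.

Step 3
Reactants: 4 furan-3-ylmethanol
Product: 5 3-(chloromethyl)furan
Conditions: SOCl2, pyridine, Et2O, 0 °C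
Reagents that add atoms: thionyl chloride, O=S(Cl)Cl
Why: Chlorodehydroxylation of a primary heterobenzylic alcohol through its chlorosulfite; the labile chloride should be used at once.

Step 4
Reactants: 5 3-(chloromethyl)furan; 3 [(2S,3S)-3-methyl-3-(4-methylpent-3-en-1-yl)oxiran-2-yl]methyl 4-methylbenzenesulfonate
Product: 7 3-{2-[(2S,3S)-3-methyl-3-(4-methylpent-3-en-1-yl)oxiran-2-yl]ethyl}furan, via furan-3-ylmethylmagnesium chloride 6 (not isolated)
Conditions: 5, Mg, THF, 0 °C → rt; then 3, Li2CuCl4 (cat.), THF, –30 → 0 °C
Reagents that add atoms: none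
Why: Copper-catalysed Grignard–sulfonate cross-coupling (Kochi–Schlosser type): the organocopper species from 6 should displace the primary tosylate at C5 by SN2 faster than it attacks the hindered secondary and quaternary epoxide carbons, so C6 and C7 keep their configuration while the C4–C5 bond joins the furan unit to the geraniol chain.

Step 5
Reactants: 7 3-{2-[(2S,3S)-3-methyl-3-(4-methylpent-3-en-1-yl)oxiran-2-yl]ethyl}furan
Product: 9 (2E)-5-[(2S,3S)-3-[2-(furan-3-yl)ethyl]-2-methyloxiran-2-yl]-2-methylpent-2-enal, via allylic alcohol 8 (not isolated)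
Conditions: SeO2 (cat.), t-BuOOH, CH2Cl2, 0 °C → rt; then MnO2, CH2Cl2, rt
Reagents that add atoms: tert-butyl hydroperoxide, CC(C)(C)OO; selenium dioxide, O=[Se]=O (oxygen relay)
Why: Selenium dioxide allylic oxidation (ene reaction, then [2,3]-sigmatropic shift) should attack the only olefin of 7 at its (E)-methyl group, which fixes the 10E geometry and places oxygen on C12; MnO2 then oxidises allylic alcohol 8 selectively, so that any alcohol/aldehyde mixture converges on enal 9.

Step 6
Reactants: 9 (2E)-5-[(2S,3S)-3-[2-(furan-3-yl)ethyl]-2-methyloxiran-2-yl]-2-methylpent-2-enal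
Product: 10 (4R,5E)-8-[(2S,3S)-3-[2-(furan-3-yl)ethyl]-2-methyloxiran-2-yl]-5-methylocta-1,5-dien-4-ol
Conditions: B-allyldiisopinocampheylborane from (–)-α-pinene [lIpc2B(allyl)], Et2O, –78 °C; then NaOH, H2O2, 0 °C
Reagents that add atoms: B-allyldiisopinocampheylborane (from (–)-α-pinene), C=CCB([C@H]1C[C@H]2C[C@@H]([C@@H]1C)C2(C)C)[C@H]1C[C@H]2C[C@@H]([C@@H]1C)C2(C)C
Why: Brown allylation through a closed chair transition state; the isopinocampheyl groups derived from (–)-α-pinene should direct the allyl group to the aldehyde face that gives the (R)-carbinol (the antipodal reagent is the one that gives (S)-carbinols from aldehydes of this priority pattern), so C12 is set by the reagent alone and the remote epoxide has no influence.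

Step 7
Reactants: 10 (4R,5E)-8-[(2S,3S)-3-[2-(furan-3-yl)ethyl]-2-methyloxiran-2-yl]-5-methylocta-1,5-dien-4-ol
Product: 11 (4R,5E)-8-[(2S,3S)-3-[2-(furan-3-yl)ethyl]-2-methyloxiran-2-yl]-5-methylocta-1,5-dien-4-yl acetate
Conditions: Ac2O, Et3N, DMAP (cat.), CH2Cl2, 0 °C → rt
Reagents that add atoms: acetic anhydride, CC(=O)OC(C)=O
Why: DMAP-catalysed acylation of the only hydroxyl group in the molecule; no stereocentre is touched, and because the two primary hydroxyls of the target do not yet exist, no selectivity problem arises.

Step 8
Reactants: 11 (4R,5E)-8-[(2S,3S)-3-[2-(furan-3-yl)ethyl]-2-methyloxiran-2-yl]-5-methylocta-1,5-dien-4-yl acetate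
Product: 12 (5R,6E)-9-[(2S,3S)-3-[2-(furan-3-yl)ethyl]-2-methyloxiran-2-yl]-2,6-dimethylnona-2,6-dien-5-yl acetate
Conditions: second-generation Grubbs catalyst RuCl2(=CHPh)(H2IMes)(PCy3) (cat.), 2-methylbut-2-ene, CH2Cl2, 40 °C
Reagents that add atoms: 2-methylbut-2-ene, CC=C(C)C
Why: Olefin cross-metathesis: the monosubstituted terminal alkene should exchange its methylene for the isopropylidene of 2-methylbut-2-ene, while the trisubstituted C10=C11 bond, the furan, the epoxide and the allylic acetate are not substrates for the ruthenium carbene.

Step 9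
Reactants: 12 (5R,6E)-9-[(2S,3S)-3-[2-(furan-3-yl)ethyl]-2-methyloxiran-2-yl]-2,6-dimethylnona-2,6-dien-5-yl acetate
Product: 15 (2Z,6S,7S,10E,12R)-12-acetoxy-6,7-epoxy-3-(hydroxymethyl)-7,11,15-trimethylhexadeca-2,10,14-trien-1-ol (CNP0252194.1), via endoperoxide 13 (not isolated), via enedial 14 (not isolated)
Conditions: O2, hν, 5,10,15,20-tetraphenylporphyrin (cat.), CH2Cl2, –78 °C; then Me2S, –78 → –20 °C; then NaBH4, CeCl3·7H2O, MeOH, –78 → –40 °C
Reagents that add atoms: oxygen, O=O
Why: Singlet oxygen should add in a concerted suprafacial [4+2] cycloaddition across furan C2 and C5 (target C20 and C1) to give the 2,3,7-trioxabicyclo[2.2.1]heptene 13. Dimethyl sulfide then cleaves the O–O bond and the bicycle collapses to the (Z)-enedial 14. Luche reduction converts both aldehydes by 1,2-hydride addition into the C1 and C20 carbinols. The closest known reaction types are the photooxygenation of 3-alkylfurans with reductive work-up to cis-1,4-enedicarbonyls and the Luche reduction of cis-enediones to cis-enediols. The only ring closed is the transient peroxide bridge of 13 (pericyclic [4+2] closure), which does not survive, so the net result is opening of the furan ring. No new stereocentre remains in 15 because the bridgeheads of 13 are destroyed, and the Z geometry of C2=C3 is fixed by the ring: it is the former furan C3=C4 bond, whose substituents C20 and C1 are held cis. The step needs chemoselectivity for the furan over the C14=C15 and C10=C11 olefins, which should follow from the much faster cycloaddition of furans compared with the ene reaction of trisubstituted alkenes, the low temperature and the deactivation of C10=C11 by its allylic acetate. It also needs hydride selectivity for the aldehydes over acetate and epoxide, which low-temperature Luche conditions provide, and it frees the two primary hydroxyls only at the end and without acid.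

## Compound list

1 | geraniol, (2E)-3,7-dimethylocta-2,6-dien-1-ol | CC(C)=CCC/C(C)=C/CO | starting material
2 | [(2S,3S)-3-methyl-3-(4-methylpent-3-en-1-yl)oxiran-2-yl]methanol | CC(C)=CCC[C@]1(C)O[C@H]1CO | intermediate
3 | [(2S,3S)-3-methyl-3-(4-methylpent-3-en-1-yl)oxiran-2-yl]methyl 4-methylbenzenesulfonate | CC(C)=CCC[C@]1(C)O[C@H]1COS(=O)(=O)c1ccc(C)cc1 | intermediate
4 | furan-3-ylmethanol | OCc1ccoc1 | starting material
5 | 3-(chloromethyl)furan | ClCc1ccoc1 | intermediate
6 | furan-3-ylmethylmagnesium chloride | Cl[Mg]Cc1ccoc1 | intermediate
7 | 3-{2-[(2S,3S)-3-methyl-3-(4-methylpent-3-en-1-yl)oxiran-2-yl]ethyl}furan | CC(C)=CCC[C@]1(C)O[C@H]1CCc1ccoc1 | intermediate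
8 | (2E)-5-[(2S,3S)-3-[2-(furan-3-yl)ethyl]-2-methyloxiran-2-yl]-2-methylpent-2-en-1-ol | OC/C(C)=C/CC[C@]1(C)O[C@H]1CCc1ccoc1 | intermediate
9 | (2E)-5-[(2S,3S)-3-[2-(furan-3-yl)ethyl]-2-methyloxiran-2-yl]-2-methylpent-2-enal | O=C/C(C)=C/CC[C@]1(C)O[C@H]1CCc1ccoc1 | intermediate
10 | (4R,5E)-8-[(2S,3S)-3-[2-(furan-3-yl)ethyl]-2-methyloxiran-2-yl]-5-methylocta-1,5-dien-4-ol | C=CC[C@@H](O)/C(C)=C/CC[C@]1(C)O[C@H]1CCc1ccoc1 | intermediate
11 | (4R,5E)-8-[(2S,3S)-3-[2-(furan-3-yl)ethyl]-2-methyloxiran-2-yl]-5-methylocta-1,5-dien-4-yl acetate | C=CC[C@@H](OC(C)=O)/C(C)=C/CC[C@]1(C)O[C@H]1CCc1ccoc1 | intermediate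
12 | (5R,6E)-9-[(2S,3S)-3-[2-(furan-3-yl)ethyl]-2-methyloxiran-2-yl]-2,6-dimethylnona-2,6-dien-5-yl acetate | CC(=O)O[C@H](CC=C(C)C)/C(C)=C/CC[C@]1(C)O[C@H]1CCc1ccoc1 | intermediate
13 | (5R,6E)-2,6-dimethyl-9-[(2S,3S)-2-methyl-3-[2-(2,3,7-trioxabicyclo[2.2.1]hept-5-en-5-yl)ethyl]oxiran-2-yl]nona-2,6-dien-5-yl acetate (bridgehead configuration not defined) | CC(=O)O[C@H](CC=C(C)C)/C(C)=C/CC[C@]1(C)O[C@H]1CCC1=CC2OOC1O2 | intermediate
14 | (5R,6E)-9-[(2S,3S)-3-[(3Z)-3-formyl-5-oxopent-3-en-1-yl]-2-methyloxiran-2-yl]-2,6-dimethylnona-2,6-dien-5-yl acetate | CC(=O)O[C@H](CC=C(C)C)/C(C)=C/CC[C@]1(C)O[C@H]1CC/C(=C/C=O)C=O | intermediate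
15 | (2Z,6S,7S,10E,12R)-12-acetoxy-6,7-epoxy-3-(hydroxymethyl)-7,11,15-trimethylhexadeca-2,10,14-trien-1-ol | CC(=O)O[C@H](CC=C(C)C)/C(C)=C/CC[C@]1(C)O[C@H]1CC/C(=C/CO)CO | target

## Step count and least certain steps

Total step count: 9. Longest linear sequence: 8 steps (1 to 15 through steps 1, 2, 4, 5, 6, 7, 8, 9); step 3 is the one-step side branch that joins at step 4.

**Step 9 (key step).** The most likely failure is competing ene oxygenation of the C14=C15 isopropylidene during the photooxygenation, because it is the one electron-rich trisubstituted olefin left. A second risk lies in the hydride stage: the half-reduced hydroxy-aldehyde can close to a lactol and re-aromatise to the furan, or suffer conjugate reduction. The fallback sets out from 11, whose terminal alkene is monosubstituted and inert to singlet oxygen. The same photooxygenation should give the endoperoxide F1, sulfide reduction the enedial F2, and Luche reduction the allyl diol F3. Cross-metathesis of F3 with 2-methylbut-2-ene under the conditions of step 8 then installs the isopropylidene last and comes back to the route at 15. This changes the endgame so that singlet oxygen never meets the ene-active olefin.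

**Step 4.** The most likely failures are opening or Lewis-acid rearrangement of the epoxide by the Grignard reagent and its magnesium halide, attack of the furylmethyl nucleophile through ring C2, and Wurtz dimerisation while 6 is formed. The fallback forms the C4–C5 bond as an olefin and sets out from 2 and 5. Parikh–Doering oxidation of 2 should give the epoxy aldehyde F4. Chloride 5 and PPh3 give the phosphonium salt F5. Its ylide (NaN(SiMe3)2, THF, –78 °C) should add to F4 to give the alkene F6 as an E/Z mixture, which is of no consequence. Diimide (2-nitrobenzenesulfonyl hydrazide, Et3N) should saturate the disubstituted C4=C5 bond in preference to the trisubstituted olefin and leave the furan. The fallback comes back to the route at 7.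

**Step 5.** The most likely failures are oxidative degradation of the furan by the peroxide/selenium system and acid-promoted opening of the epoxide by seleninic acid. The fallback carries out the allylic oxidation before the furan is present and sets out from 3. SeO2/t-BuOOH followed by a NaBH4 work-up should give the hydroxy tosylate F7. Silylation (t-BuMe2SiCl, imidazole) gives the silyl ether F8. Coupling with 6 under the conditions of step 4 gives the furan silyl ether F9. Bu4NF then releases allylic alcohol 8, where the fallback comes back to the route; 8 is oxidised to 9 with MnO2 as in step 5.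

**Step 6.** The most likely failure is insufficient facial selectivity at C12. The existing stereocentres are too remote to help, and the minor C12 epimer is a diastereomer that may be hard to separate; any shortfall in the enantiomeric purity from step 1 shows up the same way. The fallback replaces reagent-controlled addition by reagent-controlled reduction and sets out from 9. AllylMgBr (THF, –78 °C) should give the C12 epimer mixture F10. MnO2 oxidises it to the dienone F11. Corey–Bakshi–Shibata reduction with (S)-1-methyl-3,3-diphenyltetrahydro-1H,3H-pyrrolo[1,2-c][1,3,2]oxazaborole and catecholborane at –78 °C should place hydride so that the branched alkenyl group acts as the large substituent and the (R)-carbinol results. The fallback comes back to the route at 10.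

## Further compounds

F1 | step 9 | (4R,5E)-5-methyl-8-[(2S,3S)-2-methyl-3-[2-(2,3,7-trioxabicyclo[2.2.1]hept-5-en-5-yl)ethyl]oxiran-2-yl]octa-1,5-dien-4-yl acetate (bridgehead configuration not defined) | C=CC[C@@H](OC(C)=O)/C(C)=C/CC[C@]1(C)O[C@H]1CCC1=CC2OOC1O2
F2 | step 9 | (4R,5E)-8-[(2S,3S)-3-[(3Z)-3-formyl-5-oxopent-3-en-1-yl]-2-methyloxiran-2-yl]-5-methylocta-1,5-dien-4-yl acetate | C=CC[C@@H](OC(C)=O)/C(C)=C/CC[C@]1(C)O[C@H]1CC/C(=C/C=O)C=O
F3 | step 9 | (4R,5E)-8-[(2S,3S)-3-[(3Z)-5-hydroxy-3-(hydroxymethyl)pent-3-en-1-yl]-2-methyloxiran-2-yl]-5-methylocta-1,5-dien-4-yl acetate | C=CC[C@@H](OC(C)=O)/C(C)=C/CC[C@]1(C)O[C@H]1CC/C(=C/CO)CO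
F4 | step 4 | (2R,3S)-3-methyl-3-(4-methylpent-3-en-1-yl)oxirane-2-carbaldehyde | CC(C)=CCC[C@]1(C)O[C@H]1C=O
F5 | step 4 | (furan-3-ylmethyl)triphenylphosphonium chloride | C(c1ccoc1)[P+](c1ccccc1)(c1ccccc1)c1ccccc1.[Cl-]
F6 | step 4 | 3-{2-[(2S,3S)-3-methyl-3-(4-methylpent-3-en-1-yl)oxiran-2-yl]ethenyl}furan (E/Z mixture) | CC(C)=CCC[C@]1(C)O[C@H]1C=Cc1ccoc1
F7 | step 5 | [(2S,3S)-3-[(3E)-5-hydroxy-4-methylpent-3-en-1-yl]-3-methyloxiran-2-yl]methyl 4-methylbenzenesulfonate | OC/C(C)=C/CC[C@]1(C)O[C@H]1COS(=O)(=O)c1ccc(C)cc1
F8 | step 5 | [(2S,3S)-3-[(3E)-5-{[tert-butyl(dimethyl)silyl]oxy}-4-methylpent-3-en-1-yl]-3-methyloxiran-2-yl]methyl 4-methylbenzenesulfonate | CC(C)(C)[Si](C)(C)OC/C(C)=C/CC[C@]1(C)O[C@H]1COS(=O)(=O)c1ccc(C)cc1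
F9 | step 5 | tert-butyl{[(2E)-5-[(2S,3S)-3-[2-(furan-3-yl)ethyl]-2-methyloxiran-2-yl]-2-methylpent-2-en-1-yl]oxy}dimethylsilane | CC(C)(C)[Si](C)(C)OC/C(C)=C/CC[C@]1(C)O[C@H]1CCc1ccoc1
F10 | step 6 | (5E)-8-[(2S,3S)-3-[2-(furan-3-yl)ethyl]-2-methyloxiran-2-yl]-5-methylocta-1,5-dien-4-ol (mixture of C4 epimers) | C=CCC(O)/C(C)=C/CC[C@]1(C)O[C@H]1CCc1ccoc1
F11 | step 6 | (5E)-8-[(2S,3S)-3-[2-(furan-3-yl)ethyl]-2-methyloxiran-2-yl]-5-methylocta-1,5-dien-4-one | C=CCC(=O)/C(C)=C/CC[C@]1(C)O[C@H]1CCc1ccoc1
A1 | alternative 1 | (3E)-1-iodo-4,8-dimethylnona-3,7-diene | CC(C)=CCC/C(C)=C/CCI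
A2 | alternative 1 | dimethyl (2Z)-2-[(3E)-4,8-dimethylnona-3,7-dien-1-yl]but-2-enedioate | CC(C)=CCC/C(C)=C/CC/C(=C/C(=O)OC)C(=O)OC
A3 | alternative 2 | 4-methylpent-3-en-1-yl N,N-di(propan-2-yl)carbamate | CC(C)=CCCOC(=O)N(C(C)C)C(C)C
A4 | alternative 2 | 2-[(2Z)-5-[(2S,3S)-3-[2-(furan-3-yl)ethyl]-2-methyloxiran-2-yl]pent-2-en-2-yl]-4,4,5,5-tetramethyl-1,3,2-dioxaborolane (boron trans to C9) | CC1(C)OB(OC1(C)C)/C(C)=C/CC[C@]1(C)O[C@H]1CCc1ccoc1
A5 | alternative 2 | (5R,6E)-9-[(2S,3S)-3-[2-(furan-3-yl)ethyl]-2-methyloxiran-2-yl]-2,6-dimethylnona-2,6-dien-5-ol | CC(C)=CC[C@@H](O)/C(C)=C/CC[C@]1(C)O[C@H]1CCc1ccoc1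
A6 | alternative 3 | 3-{2-[(2S,3S)-3-methyl-3-[(3E)-4-methyl-5-[(2-methylbut-3-en-2-yl)oxy]pent-3-en-1-yl]oxiran-2-yl]ethyl}furan | C=CC(C)(C)OC/C(C)=C/CC[C@]1(C)O[C@H]1CCc1ccoc1
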